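The only stereocentre of the target, C2'', sits in the dihydrofuran ring fused to ring B across C3'–C4'. Cutting C3'–C3'' and O–C2'' turns that ring and its hydroxyisopropyl arm into isoprene plus an isoflavone bearing a 4'-OH next to a 3'-iodide. C3' is the carbon flanked by the 2'- and 4'-oxygens, the site a resorcinol iodinates. One enantioselective palladium-catalysed diene heteroannulation on the complete isoflavone then forms both bonds, the ring and the R centre. The precursor is the 5,7,2'-tri-O-benzyl-3'-iodo-4'-hydroxyisoflavone, built from 2-iodoresorcinol and phloroacetophenone through a chalcone and an oxidative aryl shift; alkene hydration and hydrogenolysis complete the synthesis.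

Key step: step 7

Remark on locants: isoflavone numbering is used, with primes for ring B and double primes for the dihydrofuran carbons (C2'' is the stereocentre, C3'' its CH2 neighbour).

Assumption: L* in step 7 is an enantiopure phosphine ligand (first choice a tert-butanesulfinamide-derived monophosphine of the TY-Phos type, second choice an atropisomeric bisphosphine such as DTBM-SEGPHOS). Its sense of induction for an iodide lying between two oxygens cannot be predicted safely, so the antipode that gives 2R is to be fixed in a pilot run.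

Step 1
Reactants: 1 2-iodobenzene-1,3-diol
Product: 3 2,4-dihydroxy-3-iodobenzaldehyde, via iminium chloride 2 (not isolated)
Conditions: POCl3 (1.2 equiv), DMF (1.5 equiv), MeCN, −15 °C to rt; then H2O, 50 °C
Reagents that add atoms: N,N-dimethylformamide, CN(C)C=O (formyl carbon); water, O (carbonyl oxygen, on hydrolysis)
Why: Vilsmeier–Haack formylation: the chloroiminium ion attacks C4 (equivalent to C6), para to one hydroxyl and ortho to the other, the aryl iminium salt resists a second attack and is hydrolysed to the aldehyde, and the low temperature should keep the acid-sensitive C–I bond in place.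

Step 2
Reactants: 3 2,4-dihydroxy-3-iodobenzaldehyde
Product: 4 2-hydroxy-3-iodo-4-(methoxymethoxy)benzaldehyde
Conditions: MOMCl (1.1 equiv), K2CO3, acetone, 0 °C to rt
Reagents that add atoms: chloromethyl methyl ether, COCCl
Why: Williamson-type O-alkylation under mild base should take the 4-OH, which is the more acidic phenol (para to the formyl group) and is not held in the hydrogen bond to the carbonyl group that ties up the 2-OH.

Step 3
Reactants: 4 2-hydroxy-3-iodo-4-(methoxymethoxy)benzaldehyde
Product: 5 2-(benzyloxy)-3-iodo-4-(methoxymethoxy)benzaldehyde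
Conditions: BnBr, K2CO3, DMF, 60 °C
Reagents that add atoms: benzyl bromide, BrCc1ccccc1
Why: Williamson etherification of the remaining chelated 2-OH with the reactive benzyl bromide on mild heating; the MOM acetal, the aldehyde and the aryl iodide are stable to K2CO3.

Step 4
Reactants: 6 1-(2,4,6-trihydroxyphenyl)ethan-1-one
Product: 7 1-[2,4-bis(benzyloxy)-6-hydroxyphenyl]ethan-1-one
Conditions: BnBr (2.1 equiv), K2CO3, DMF, rt to 50 °C
Reagents that add atoms: benzyl bromide, BrCc1ccccc1
Why: Williamson etherification under stoichiometric control: the 4-OH and one ortho OH are alkylated, while the last ortho OH, held in a strong hydrogen bond to the ketone, should stay free, as is general for 2-hydroxyacetophenones.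

Step 5
Reactants: 5 2-(benzyloxy)-3-iodo-4-(methoxymethoxy)benzaldehyde; 7 1-[2,4-bis(benzyloxy)-6-hydroxyphenyl]ethan-1-one
Product: 8 (2E)-1-[2,4-bis(benzyloxy)-6-hydroxyphenyl]-3-[2-(benzyloxy)-3-iodo-4-(methoxymethoxy)phenyl]prop-2-en-1-one
Conditions: KOH (50% aq), EtOH/THF, rt
Reagents that add atoms: none
Why: Claisen–Schmidt condensation (crossed aldol addition of the methyl ketone enolate to the non-enolisable aldehyde, then E1cB dehydration) gives the thermodynamically preferred E-enone; the ethers, the MOM acetal and the aryl iodide are inert to hydroxide.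

Step 6
Reactants: 8 (2E)-1-[2,4-bis(benzyloxy)-6-hydroxyphenyl]-3-[2-(benzyloxy)-3-iodo-4-(methoxymethoxy)phenyl]prop-2-en-1-one
Product: 10 5,7-bis(benzyloxy)-3-[2-(benzyloxy)-4-hydroxy-3-iodophenyl]-4H-chromen-4-one, via keto acetal 9 (not isolated)
Conditions: Tl(NO3)3·3H2O (1.1 equiv), MeOH/HC(OMe)3, rt; then 10% HCl, MeOH/THF, 55 °C
Reagents that add atoms: none
Why: Oxidative rearrangement of a 2'-hydroxychalcone with trivalent thallium: methanol adds as the enone is oxythallated, the electron-rich 2,4-dioxygenated ring B shifts from the β- to the α-carbon as monovalent thallium leaves, and the resulting β-keto dimethyl acetal is closed by acid to ring C (attack of the ring A phenol, loss of two methanol) while the same acid cleaves the MOM acetal and leaves the benzyl ethers and the iodide alone.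

Step 7
Reactants: 10 5,7-bis(benzyloxy)-3-[2-(benzyloxy)-4-hydroxy-3-iodophenyl]-4H-chromen-4-one; 11 2-methylbuta-1,3-diene (isoprene, 5 equiv)
Product: 12 5,7-bis(benzyloxy)-3-[(2R)-4-(benzyloxy)-2-(prop-1-en-2-yl)-2,3-dihydro-1-benzofuran-5-yl]-4H-chromen-4-one
Conditions: Pd2(dba)3 (2.5 mol%), chiral phosphine L* (10 mol%), K2CO3 (2 equiv), toluene, sealed tube, 80 °C
Reagents that add atoms: none
Why: Zerovalent palladium inserts into the C3'–I bond of 10, the aryl–palladium bond adds across the monosubstituted double bond of 11 with the aryl group going to its CH2 (C3'–C3'' formed), and the resulting 2-methylallyl palladium complex is captured at its internal carbon by the C4' phenoxide (O–C2'' formed), which returns zerovalent palladium. This is the Larock heteroannulation of ortho-iodophenols with 1,3-dienes, which with isoprene gives 2-isopropenyl-2,3-dihydrobenzofurans and has ligand-controlled enantioselective versions; only the position of the iodide between two oxygens is new for the substrate. The dihydrofuran ring closes by 5-exo attack of oxygen on the allyl unit, the alternative attack at the CH2 terminus requiring a seven-membered ring. C2'' is set as R by the chiral ligand on palladium: the two faces of the allyl complex exchange through the sigma-bonded form at the unsubstituted CH2 terminus faster than the C–O bond forms, so the ligand decides which diastereomeric complex cyclizes. The step needs insertion regioselectivity, secured by the preference of the bulky aryl group for the terminal carbon of the less substituted alkene, and site selectivity between the two ring B oxygens, secured by the benzyl ether on O2', which leaves O4' as the only nucleophile; carboxylate-free conditions at 80 °C should disfavour C–H arylation of that benzyl group.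

Step 8
Reactants: 12 5,7-bis(benzyloxy)-3-[(2R)-4-(benzyloxy)-2-(prop-1-en-2-yl)-2,3-dihydro-1-benzofuran-5-yl]-4H-chromen-4-one
Product: 13 5,7-bis(benzyloxy)-3-[(2R)-4-(benzyloxy)-2-(2-hydroxypropan-2-yl)-2,3-dihydro-1-benzofuran-5-yl]-4H-chromen-4-one
Conditions: Co(acac)2 (20 mol%), PhSiH3 (2.5 equiv), O2 (1 atm), THF/i-PrOH, rt
Reagents that add atoms: dioxygen, O=O
Why: Mukaiyama hydration: a cobalt hydride made from the silane transfers a hydrogen atom to the terminal CH2 (Markovnikov sense), the tertiary radical is trapped by O2 and the peroxide is reduced in the flask to the alcohol; the 1,1-disubstituted alkene should react ahead of the trisubstituted, electron-poor chromone C2=C3 bond, and C2'' is not a radical site, so its R configuration is kept.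

Step 9
Reactants: 13 5,7-bis(benzyloxy)-3-[(2R)-4-(benzyloxy)-2-(2-hydroxypropan-2-yl)-2,3-dihydro-1-benzofuran-5-yl]-4H-chromen-4-one
Product: 14 5,7-dihydroxy-3-[(2R)-4-hydroxy-2-(2-hydroxypropan-2-yl)-2,3-dihydro-1-benzofuran-5-yl]-4H-chromen-4-one
Conditions: H2 (1 atm), 10% Pd/C, EtOAc/MeOH, rt, stopped when debenzylation is complete
Reagents that add atoms: none
Why: Catalytic hydrogenolysis of the three benzyl aryl ethers; the O–C2'' bond is a non-benzylic alkyl aryl ether and the tertiary alcohol is not benzylic, so neither is cleaved, the stereocentre is untouched, and the conjugated trisubstituted chromone double bond is reduced only slowly.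

Compound list
1 | 2-iodobenzene-1,3-diol | Oc1cccc(O)c1I | starting material
2 | [(2,4-dihydroxy-3-iodophenyl)methylidene]dimethylammonium chloride | C[N+](C)=Cc1ccc(O)c(I)c1O.[Cl-] | intermediate
3 | 2,4-dihydroxy-3-iodobenzaldehyde | O=Cc1ccc(O)c(I)c1O | intermediate
4 | 2-hydroxy-3-iodo-4-(methoxymethoxy)benzaldehyde | COCOc1ccc(C=O)c(O)c1I | intermediate
5 | 2-(benzyloxy)-3-iodo-4-(methoxymethoxy)benzaldehyde | COCOc1ccc(C=O)c(OCc2ccccc2)c1I | intermediate
6 | 1-(2,4,6-trihydroxyphenyl)ethan-1-one | CC(=O)c1c(O)cc(O)cc1O | starting material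
7 | 1-[2,4-bis(benzyloxy)-6-hydroxyphenyl]ethan-1-one | CC(=O)c1c(O)cc(OCc2ccccc2)cc1OCc1ccccc1 | intermediate
8 | (2E)-1-[2,4-bis(benzyloxy)-6-hydroxyphenyl]-3-[2-(benzyloxy)-3-iodo-4-(methoxymethoxy)phenyl]prop-2-en-1-one | COCOc1ccc(/C=C/C(=O)c2c(O)cc(OCc3ccccc3)cc2OCc2ccccc2)c(OCc2ccccc2)c1I | intermediate
9 | 1-[2,4-bis(benzyloxy)-6-hydroxyphenyl]-2-[2-(benzyloxy)-3-iodo-4-(methoxymethoxy)phenyl]-3,3-dimethoxypropan-1-one (racemic) | COCOc1ccc(C(C(OC)OC)C(=O)c2c(O)cc(OCc3ccccc3)cc2OCc2ccccc2)c(OCc2ccccc2)c1I | intermediate
10 | 5,7-bis(benzyloxy)-3-[2-(benzyloxy)-4-hydroxy-3-iodophenyl]-4H-chromen-4-one | Oc1ccc(-c2coc3cc(OCc4ccccc4)cc(OCc4ccccc4)c3c2=O)c(OCc2ccccc2)c1I | intermediate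
11 | 2-methylbuta-1,3-diene (isoprene) | C=CC(C)=C | starting material
12 | 5,7-bis(benzyloxy)-3-[(2R)-4-(benzyloxy)-2-(prop-1-en-2-yl)-2,3-dihydro-1-benzofuran-5-yl]-4H-chromen-4-one | C=C(C)[C@H]1Cc2c(ccc(-c3coc4cc(OCc5ccccc5)cc(OCc5ccccc5)c4c3=O)c2OCc2ccccc2)O1 | intermediate
13 | 5,7-bis(benzyloxy)-3-[(2R)-4-(benzyloxy)-2-(2-hydroxypropan-2-yl)-2,3-dihydro-1-benzofuran-5-yl]-4H-chromen-4-one | CC(C)(O)[C@H]1Cc2c(ccc(-c3coc4cc(OCc5ccccc5)cc(OCc5ccccc5)c4c3=O)c2OCc2ccccc2)O1 | intermediate
14 | 5,7-dihydroxy-3-[(2R)-4-hydroxy-2-(2-hydroxypropan-2-yl)-2,3-dihydro-1-benzofuran-5-yl]-4H-chromen-4-one | CC(C)(O)[C@H]1Cc2c(ccc(-c3coc4cc(O)cc(O)c4c3=O)c2O)O1 | target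

Total step count: 9. Longest linear sequence: 8 steps (steps 1, 2, 3, 5, 6, 7, 8 and 9, from 2-iodoresorcinol).

Steps most likely to fail

Step 7. Insertion of the diene at the crowded aryl–palladium centre may be slow, so that hydrodeiodination or C–H arylation of the neighbouring benzyl ether takes over. Facial discrimination in the C–O bond formation may be low, and the product, an allylic aryl ether, may be re-ionised by palladium and lose enantiopurity on long reaction times. The fallback gives up the annulation and builds the ring by epoxide opening, setting out from 10 and coming back at 13, so that step 8 is bypassed as well. Silylation of 10 (TBSCl, imidazole, DMF) should give the tert-butyldimethylsilyl ether F1. Stille coupling with tributyl(3-methylbut-2-en-1-yl)stannane (Pd(PPh3)4, DMF, 90 °C) should give the 3'-prenyl compound F2. Shi epoxidation of the prenyl double bond with the L-fructose-derived ketone 1,2:4,5-di-O-isopropylidene-β-L-erythro-2,3-hexodiulo-2,6-pyranose (the enantiomer of the usual D-fructose-derived catalyst), KHSO5 (as 2KHSO5·KHSO4·K2SO4) and K2CO3 in MeCN/dimethoxymethane/aqueous buffer at 0 °C is expected to give the (2S)-oxirane F3. Bu4NF in THF then frees the C4' phenoxide, which opens the epoxide 5-exo at its secondary carbon with inversion and should give 13 with the R configuration.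

Step 6. The 2'-hydroxychalcone may cyclize through its own phenol (aurone or flavone formation) instead of undergoing the aryl shift, and the iodine between two oxygens may be lost or may migrate during the acidic ring closure. The fallback replaces the oxidative aryl shift by the acyl shift of a chalcone epoxide, setting out from 8 and coming back at 10. MOMCl and NaH in DMF at 0 °C should give the bis-MOM chalcone F4. Weitz–Scheffer epoxidation (H2O2, NaOH, MeOH/THF, 0 °C) should give the racemic trans-epoxy ketone F5. Brief treatment with BF3·OEt2 in CH2Cl2 at 0 °C opens the epoxide at the carbon next to ring B and shifts the aroyl group to it, which should give the 2-aryl-3-oxopropanal F6. HCl in MeOH at 50 °C removes both MOM groups, and the freed ring A phenol condenses with the aldehyde to give 10.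

Step 8. Hydrogen-atom transfer may also reach the chromone C2=C3 bond, or the tertiary radical may be reduced to the isopropyl group instead of being oxygenated. The fallback is ionic Markovnikov hydration, setting out from 12 and coming back at 13. Oxymercuration with Hg(OAc)2 in THF/H2O at rt should give the acetoxymercurio alcohol F7 (a mixture of epimers at the carbinol carbon, not isolated). Short demercuration with NaBH4 in aqueous NaOH at 0 °C should then give 13, the extra stereocentre vanishing as the C–Hg bond becomes C–H.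

Further compounds
F1 | step 7 | 5,7-bis(benzyloxy)-3-[2-(benzyloxy)-4-{[tert-butyl(dimethyl)silyl]oxy}-3-iodophenyl]-4H-chromen-4-one | CC(C)(C)[Si](C)(C)Oc1ccc(-c2coc3cc(OCc4ccccc4)cc(OCc4ccccc4)c3c2=O)c(OCc2ccccc2)c1I
F2 | step 7 | 5,7-bis(benzyloxy)-3-[2-(benzyloxy)-4-{[tert-butyl(dimethyl)silyl]oxy}-3-(3-methylbut-2-en-1-yl)phenyl]-4H-chromen-4-one | CC(C)=CCc1c(O[Si](C)(C)C(C)(C)C)ccc(-c2coc3cc(OCc4ccccc4)cc(OCc4ccccc4)c3c2=O)c1OCc1ccccc1
F3 | step 7 | 5,7-bis(benzyloxy)-3-[2-(benzyloxy)-4-{[tert-butyl(dimethyl)silyl]oxy}-3-{[(2S)-3,3-dimethyloxiran-2-yl]methyl}phenyl]-4H-chromen-4-one | CC1(C)O[C@H]1Cc1c(O[Si](C)(C)C(C)(C)C)ccc(-c2coc3cc(OCc4ccccc4)cc(OCc4ccccc4)c3c2=O)c1OCc1ccccc1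
F4 | step 6 | (2E)-1-[2,4-bis(benzyloxy)-6-(methoxymethoxy)phenyl]-3-[2-(benzyloxy)-3-iodo-4-(methoxymethoxy)phenyl]prop-2-en-1-one | COCOc1ccc(/C=C/C(=O)c2c(OCOC)cc(OCc3ccccc3)cc2OCc2ccccc2)c(OCc2ccccc2)c1I
F5 | step 6 | [2,4-bis(benzyloxy)-6-(methoxymethoxy)phenyl]{trans-3-[2-(benzyloxy)-3-iodo-4-(methoxymethoxy)phenyl]oxiran-2-yl}methanone (racemic, one enantiomer drawn) | O=C([C@@H]1O[C@H]1c1ccc(OCOC)c(I)c1OCc1ccccc1)c1c(OCOC)cc(OCc2ccccc2)cc1OCc1ccccc1
F6 | step 6 | 3-[2,4-bis(benzyloxy)-6-(methoxymethoxy)phenyl]-2-[2-(benzyloxy)-3-iodo-4-(methoxymethoxy)phenyl]-3-oxopropanal (racemic) | O=CC(c1ccc(OCOC)c(I)c1OCc1ccccc1)C(=O)c1c(OCOC)cc(OCc2ccccc2)cc1OCc1ccccc1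
F7 | step 8 | acetato{2-[(2R)-4-(benzyloxy)-5-[5,7-bis(benzyloxy)-4-oxo-4H-chromen-3-yl]-2,3-dihydro-1-benzofuran-2-yl]-2-hydroxypropyl}mercury (mixture of epimers at the carbinol carbon) | CC(O)(C[Hg]OC(C)=O)[C@H]1Cc2c(ccc(-c3coc4cc(OCc5ccccc5)cc(OCc5ccccc5)c4c3=O)c2OCc2ccccc2)O1
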